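## Structural features

The target is a cyclohexane in which all six ring carbons carry oxygen and are stereogenic. Its only other ring is an oxirane fused across C1–C6, and its only carbon branch is C7H2–OBz on the quaternary carbon C1. Locants used throughout: C1 is the oxirane carbon bearing C7, C2 and C3 are the acetoxy carbons, C4 and C5 the carbinol carbons, C6 the oxirane CH, and On the oxygen on Cn; with these the configuration is (1S,2R,3S,4R,5R,6S). In relative terms O2, O3, O4 and O5 alternate from face to face (all-trans), the oxirane oxygen lies on the face of O2 and opposite O5, and C7 stands on the face of O3 and O5. The fragile groups are the oxirane (acid, nucleophiles) and the three esters, which can migrate to a neighbouring free hydroxyl (O3 to O4 in the product, O2 to O7 during the synthesis). The skeleton is simple; the real difficulty is to sort five oxygens into three classes (O7 benzoate, O2/O3 acetates, O4/O5 free) and to put the oxirane on one face of a ring whose faces differ only through the O2/O5 pair. The key step exploits three facts: C5–C4–C3 with their all-trans oxygens are C2–C3–C4 of D-xylose, whose furanoside ring oxygen sets O3 apart from O4/O5; C1 can be the branch carbon of a 1,1-disubstituted alkene already carrying C7; and C6 can be a vinyl CH. The C1=C6 bond, later the C–C bond of the oxirane, is then the ring-closing bond of a metathesis that creates no stereocentre.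

## Logic of the disconnections

20 from 19. The two benzyl C–O bonds at O4 and O5 are cut last. Unmasking the diol at the very end means no acylation ever has to choose among hydroxyls and no base meets the finished ester pattern. The forward step must be a neutral hydrogenolysis that spares the oxirane and three esters.

19 from 18 from 17. The benzoyl–O7 bond is cut, then O7–H is traced to an arylmethyl ether. O7 must be distinguishable from O4/O5 before those are freed, so it carries a 2-naphthylmethyl ether, removable by a quinone oxidant while benzyl ethers stay. The gain is that benzoylation meets a single free hydroxyl. The demand is a buffered oxidative cleavage that tolerates the oxirane, and an acylation faster than O2-to-O7 acetyl migration.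

17 from 16 from 15. The two acetyl–O bonds are cut, then the C1–O and C6–O bonds of the oxirane. The free O2–H of 15 is the only handle that tells the faces of C1=C6 apart, so epoxidation must come before acetylation and O5 must be an ether at that point. This removes two stereocentres and returns to an all-trans cyclohexenediol. The forward step needs syn delivery of oxygen by a hydrogen-bonded peracid.

15 from 14 (key disconnection). The C1=C6 bond is cut by retro-metathesis. This opens the carbocycle to an acyclic diene whose four stereocentres are those of a sugar chain, and the ring closure itself can lose no stereochemistry. The forward step must close onto a 1,1-disubstituted alkene, so the catalyst has to load on the vinyl end and the reaction has to be dilute. Compound 14 is deliberately carried with O2 and O3 free: these are exactly the hydroxyls needed free in 15, ruthenium alkylidenes tolerate them, and three protecting-group operations disappear.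

14 from 13 from 12. The terminal C6=CH2 bond is cut (methylene ylide on the aldehyde tautomer of 13), then the anomeric C–OH is traced to the methyl glycoside 12. The anomeric carbon is the latent vinyl CH, and in 12 the furanoside ring oxygen is O3, which is what keeps O3 distinct from O4/O5 without any protecting group. The demands are an acid hydrolysis that neither cleaves arylmethyl ethers nor ionises the allylic alcohol, and a methylenation with enough ylide to absorb two hydroxyl protons without epimerising the α-carbon.

12 from 6 and 9 (through 10 and 11). The C1–C2 bond is cut. This joins the achiral three-carbon C7–C1(=CH2) unit to the sugar and creates the last stereocentre, C2, next to the ring oxygen where a chelate can control it. The gain is convergence onto a five-carbon aldehyde holding three stereocentres and a simple alkenyl bromide. The forward step must be a chelation-controlled (threo) addition, with the alkenylmetal made cold and used at once.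

9 from 7 and 8. The allylic C–O ether bond is cut. Only the allylic bromide of 8 is displaced and the vinylic bromide remains for metallation.

6 from 5, 4, 3, 2 and 1. The C5 aldehyde is traced to the primary alcohol, the O5–trityl, O2/O3–benzyl and anomeric C–OMe bonds are cut in turn. This is the standard sorting of a pentose: a furanoside fixes the ring size, a bulky temporary group takes the primary hydroxyl, and permanent benzyl ethers go onto the two hydroxyls that become O5 and O4. The demands are kinetic furanoside formation and a non-basic oxidation that leaves the α-carbon untouched.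

## Other disconnections considered

Alternative 1: The cut is the C2–O bond, with the ring traced to an achiral para-quinol. In the forward key step the dienone A1 would form a boronate hemiester with an arylboronic acid, and the B–OH would be delivered to C2 of one enone arm under a chiral amine–thiourea catalyst, giving the cis-fused dioxaborolane A2.
- In its favour: A1 is a few steps from a simple phenol, the step sets C1 (quaternary) and C2 together with the cis O1/O2 relationship the target needs, and the C7 benzoate is present from the start.
- Against it here: only two of six stereocentres are in place after the key step. C3 oxygenation trans to O2, reduction at C4, and C5/C6 functionalisation must each be won by substrate control on a β-boryloxy ketone that can revert by retro-Michael elimination. O1 must also become the oxirane oxygen, which needs a leaving group at C6 anti to it (for example a Payne-type transposition, an equilibrium).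
- Comparison: on steps to the first chiral carbocycle and on having the benzoate in place, this alternative is better than the chosen plan. On structure the chosen plan is better, since four of six stereocentres come from a sugar and one chelate. On mechanism, absolute configuration here rests on catalyst selectivity rather than on the chiral pool. Overall step economy is expected to be no better once the back end is counted.

Alternative 2: The cut is the C1–O and C4–O bonds. In the forward key step dye-sensitised singlet oxygen would add across C1 and C4 of the diene A3 to give the endoperoxide A4. Approach is expected on the face of the free O2–H (hydroxyl direction) and away from the O3 silyl ether.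
- In its favour: both oxygens enter in one pericyclic, fully atom-economic step with the benzoate already present. Metal-catalysed rearrangement, for example with Co(TPP) (divalent cobalt), would turn A4 stereospecifically into the syn bis-oxirane A5, which holds the C1–C6 oxirane on the correct face. Trans-diaxial hydrolysis of the C4–C5 oxirane at C5 would set O4/O5.
- Against it here: enantiopure A3 is not a stock compound, and as a trans-5,6-dioxygenated cyclohexa-1,3-diene it is prone to aromatise. The end game must open one of two oxiranes, at one of its two carbons, in the presence of esters.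
- Comparison: from A3 onward this alternative is shorter than the chosen plan and equal or better in atom economy. The chosen plan is better on access to the substrate and on the late selectivity problem, because it epoxidises a single alkene under hydroxyl direction rather than discriminating two oxiranes.

Alternative 3: The cut is the C1–C7 bond. In the forward key step dimethylsulfoxonium methylide would add to the C1 ketone of the inosose A6 to give the spiro-oxirane A7, with the new C–C bond equatorial and the oxygen axial by reversible betaine formation.
- In its favour: the carbocycle and C2–C5 come ready-made from myo-inositol. Benzoate opening of A7 at C7 would install the benzoate and free the tertiary O1–H in one move. The final oxirane would close by intramolecular SN2 attack of axial O1 on C6 with inversion, so its stereochemical outcome is fixed by geometry.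
- Against it here: myo-inositol is meso, so resolution or desymmetrisation and a long protecting-group sequence are needed to reach A6. The basic ylide meets a ketone flanked by alkoxy groups (epimerisation, β-elimination). The axial O6 must later be activated in preference to the equatorial O5.
- Comparison: on the certainty of the oxirane configuration and on needing no ring-forming step, this alternative is the equal or the better of the chosen plan. On step economy and protecting-group load it is clearly worse, and its absolute configuration needs a resolution.

Key step: step 10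

Remark (configuration check): the configurations of 14, 15 and 20 were checked against one another and against 1. The D-xylo chain plus a 4,5-threo carbinol reproduces (1S,2R,3S,4R,5R,6S), so no structure needed correction.

Remark (design of the precursor): the diene 14 has the fixed skeleton but carries O2/O3 free, O4/O5 as benzyl ethers and O7 as a 2-naphthylmethyl (NAP) ether. The reasons are:
- an acid-labile arylmethyl ether would not survive the glycoside hydrolysis reliably;
- the 2,3-diol is exactly what the directed epoxidation needs;
- an O7 group orthogonal to benzyl lets the benzoate go on before O4/O5 are freed, so no late acylation has to pick one hydroxyl out of three beside migrating acetates.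

Remark (assumption): 2–6, 12 and 13 are carried as anomeric mixtures and drawn without configuration at the anomeric carbon, which becomes the vinyl CH in step 9.

## Route

Step 1
Reactants: 1 D-xylose
Product: 2 methyl α/β-D-xylofuranoside
Conditions: MeOH, HCl (cat., ca. 0.5%), rt, stopped at the furanoside stage; NaHCO3
Reagents that add atoms: methanol, CO
Why: Kinetic Fischer glycosidation; five-membered ring closure is fastest, so short reaction at rt should give the furanosides before they equilibrate to pyranosides, and the anomeric mixture is immaterial because this carbon becomes the vinyl CH.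

Step 2
Reactants: 2 methyl α/β-D-xylofuranoside
Product: 3 methyl 5-O-trityl-α/β-D-xylofuranoside
Conditions: TrCl, pyridine, DMAP (cat.), rt
Reagents that add atoms: trityl chloride, ClC(c1ccccc1)(c1ccccc1)c1ccccc1
Why: Sterically selective tritylation of the only primary hydroxyl.

Step 3
Reactants: 3 methyl 5-O-trityl-α/β-D-xylofuranoside
Product: 4 methyl 2,3-di-O-benzyl-5-O-trityl-α/β-D-xylofuranoside
Conditions: NaH, BnBr, Bu4NI (cat.), DMF, 0 °C to rt
Reagents that add atoms: benzyl bromide, BrCc1ccccc1
Why: Williamson etherification of both secondary hydroxyls; trityl ether and glycoside are stable to base.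

Step 4
Reactants: 4 methyl 2,3-di-O-benzyl-5-O-trityl-α/β-D-xylofuranoside
Product: 5 methyl 2,3-di-O-benzyl-α/β-D-xylofuranoside
Conditions: TsOH·H2O (cat.), MeOH/CH2Cl2 (1:1), 0 °C to rt, short; Et3N
Reagents that add atoms: none
Why: Acid-catalysed solvolysis of the trityl ether through the trityl cation, which methanol traps; brief exposure should leave the furanoside ring size and the benzyl ethers unchanged.

Step 5
Reactants: 5 methyl 2,3-di-O-benzyl-α/β-D-xylofuranoside
Product: 6 methyl 2,3-di-O-benzyl-α/β-D-xylo-pentodialdo-1,4-furanoside
Conditions: Dess–Martin periodinane, NaHCO3, CH2Cl2, 0 °C to rt; used crude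
Reagents that add atoms: none
Why: Dess–Martin oxidation of the primary alcohol under buffered, non-basic conditions, chosen to avoid epimerisation of the α-alkoxy aldehyde at C4 of the sugar.

Step 6
Reactants: 7 naphthalen-2-ylmethanol; 8 2,3-dibromopropene
Product: 9 2-bromoallyl 2-naphthylmethyl ether
Conditions: NaH, THF, 0 °C; then 8, Bu4NI (cat.), 0 °C to rt
Reagents that add atoms: none
Why: Williamson etherification; the alkoxide displaces only the allylic bromide (SN2), the vinylic C–Br bond being inert.

Step 7
Reactants: 9 2-bromoallyl 2-naphthylmethyl ether; 6 methyl 2,3-di-O-benzyl-α/β-D-xylo-pentodialdo-1,4-furanoside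
Product: 12 methyl 2,3-di-O-benzyl-6-deoxy-6-methylidene-7-O-(2-naphthylmethyl)-α/β-L-ido-heptofuranoside (5S carbinol), via alkenyllithium 10 (not isolated), via alkenylmagnesium bromide 11 (not isolated)
Conditions: 9 (2 equiv), t-BuLi (4 equiv), Et2O, −78 °C; MgBr2·OEt2, −78 °C; then 6, CH2Cl2/Et2O, −78 to −20 °C; aq NH4Cl
Reagents that add atoms: none
Why: Bromine–lithium exchange and transmetallation to magnesium, then Cram-chelate addition: magnesium bridges the aldehyde oxygen and the furanose ring oxygen on the α-carbon, and the alkenyl group attacks from the side of the α-hydrogen, which should give the 4,5-threo (L-ido, 5S) carbinol, that is C2 of the target with O2 trans to O3.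

Step 8
Reactants: 12 methyl 2,3-di-O-benzyl-6-deoxy-6-methylidene-7-O-(2-naphthylmethyl)-α/β-L-ido-heptofuranoside
Product: 13 2,3-di-O-benzyl-6-deoxy-6-methylidene-7-O-(2-naphthylmethyl)-L-ido-heptose (lactol, furanose/pyranose mixture)
Conditions: 1 M HCl (aq)/1,4-dioxane (1:2), 60 °C
Reagents that add atoms: water, O
Why: Acid-catalysed hydrolysis of the methyl furanoside through the furanosyl oxocarbenium ion; benzyl and NAP ethers are acid-stable, and the allylic alcohol should not ionise because the derived allyl cation would be flanked by oxygen-bearing carbons.

Step 9
Reactants: 13 2,3-di-O-benzyl-6-deoxy-6-methylidene-7-O-(2-naphthylmethyl)-L-ido-heptose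
Product: 14 (3S,4R,5S,6S)-5,6-bis(benzyloxy)-2-[(naphthalen-2-ylmethoxy)methyl]octa-1,7-diene-3,4-diol
Conditions: Ph3PCH3Br (4 equiv), KOtBu (3.8 equiv), THF, 0 °C to rt
Reagents that add atoms: methyltriphenylphosphonium bromide, C[P+](c1ccccc1)(c1ccccc1)c1ccccc1.[Br-]
Why: Wittig methylenation of the open-chain aldehyde tautomer of the lactol; the excess ylide absorbs the two hydroxyl protons, and no stereocentre is formed.

Step 10
Reactants: 14 (3S,4R,5S,6S)-5,6-bis(benzyloxy)-2-[(naphthalen-2-ylmethoxy)methyl]octa-1,7-diene-3,4-diol
Product: 15 (1S,2R,3S,4S)-3,4-bis(benzyloxy)-6-[(naphthalen-2-ylmethoxy)methyl]cyclohex-5-ene-1,2-diol (target locants: O2–H, O3–H, 4,5-di-O-benzyl, C1=C6, all-trans)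
Conditions: second-generation Grubbs catalyst RuCl2(=CHPh)(PCy3)(H2IMes) (5–10 mol%), CH2Cl2 (0.01 M), 40 °C, argon sparge
Reagents that add atoms: none
Why: Ring-closing olefin metathesis by the Chauvin mechanism: after loss of PCy3 the ruthenium benzylidene undergoes [2+2] cycloaddition and cycloreversion with the monosubstituted vinyl group and so becomes the alkylidene at C6. This alkylidene adds intramolecularly across the 1,1-disubstituted C1=CH2 bond to a bicyclic ruthenacyclobutane, whose cycloreversion releases the cyclohexene and Ru=CH2 as the propagating species, while ethylene escapes and makes the closure irreversible. The closest known reaction type is the ring-closing metathesis of carbohydrate-derived octa-1,7-dienes to polyoxygenated (carbasugar) cyclohexenes, including cases that form a trisubstituted ring alkene. The one ring closed is the six-membered carbocycle, formed by joining C1 and C6 of the eight-carbon diene with loss of the two terminal CH2 groups; a six-membered ring admits only the Z alkene, so no geometry question arises. No stereocentre is formed or touched, since C2–C5 are sp3 carbons that cannot epimerise under these neutral conditions. The selectivity needed is loading on the vinyl group and cyclisation instead of oligomerisation; the steric difference between the two alkenes should secure the first, and high dilution plus the four contiguous oxygenated carbons, all equatorial in the half-chair product, the second. The oxygen next to the initiating vinyl group is an ether, so alcohol-to-ketone isomerisation is excluded at that end, while the free O2–H sits next to the alkene reached only intramolecularly and is expected to help more than hinder.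

Step 11
Reactants: 15 (1S,2R,3S,4S)-3,4-bis(benzyloxy)-6-[(naphthalen-2-ylmethoxy)methyl]cyclohex-5-ene-1,2-diol
Product: 16 4,5-di-O-benzyl-1-[(2-naphthylmethoxy)methyl]-1,6-epoxycyclohexane-2,3-diol (oxirane oxygen cis to O2; all six ring carbons configured as in 20)
Conditions: mCPBA, NaHCO3, CH2Cl2, 0 °C
Reagents that add atoms: mCPBA (3-chloroperoxybenzoic acid), O=C(OO)c1cccc(Cl)c1
Why: Henbest hydroxyl-directed peracid epoxidation; hydrogen bonding of the pseudoequatorial allylic O2–H to the peracid should deliver oxygen to the electron-rich trisubstituted alkene on the O2 face, which is also the face away from the C5 benzyloxy group, and this sets C1 and C6.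

Step 12
Reactants: 16 4,5-di-O-benzyl-1-[(2-naphthylmethoxy)methyl]-1,6-epoxycyclohexane-2,3-diol
Product: 17 2,3-di-O-acetyl-4,5-di-O-benzyl-1-[(2-naphthylmethoxy)methyl]-1,6-epoxycyclohexane-2,3-diol
Conditions: Ac2O, pyridine, DMAP (cat.), 0 °C to rt
Reagents that add atoms: acetic anhydride, CC(=O)OC(C)=O
Why: DMAP-catalysed acylation of the two secondary hydroxyls; the oxirane is syn to O2, so Payne-type migration is geometrically impossible under the mild base.

Step 13
Reactants: 17 2,3-di-O-acetyl-4,5-di-O-benzyl-1-[(2-naphthylmethoxy)methyl]-1,6-epoxycyclohexane-2,3-diol
Product: 18 2,3-di-O-acetyl-4,5-di-O-benzyl-1-(hydroxymethyl)-1,6-epoxycyclohexane-2,3-diol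
Conditions: DDQ, CH2Cl2/pH 7 phosphate buffer (10:1), 0 °C to rt
Reagents that add atoms: none
Why: Oxidative cleavage of the electron-rich NAP ether by DDQ (hydride abstraction, oxocarbenium ion, hydrolysis to 2-naphthaldehyde); the less electron-rich benzyl ethers should remain, and the buffer protects the oxirane.

Step 14
Reactants: 18 2,3-di-O-acetyl-4,5-di-O-benzyl-1-(hydroxymethyl)-1,6-epoxycyclohexane-2,3-diol
Product: 19 2,3-di-O-acetyl-4,5-di-O-benzyl-1-(benzoyloxymethyl)-1,6-epoxycyclohexane-2,3-diol
Conditions: BzCl, pyridine, CH2Cl2, 0 °C
Reagents that add atoms: benzoyl chloride, O=C(Cl)c1ccccc1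
Why: Acylation of the only free hydroxyl, a primary alcohol, which at 0 °C should be faster than acetyl migration from O2 to O7.

Step 15
Reactants: 19 2,3-di-O-acetyl-4,5-di-O-benzyl-1-(benzoyloxymethyl)-1,6-epoxycyclohexane-2,3-diol
Product: 20 (1S,2R,3S,4R,5R,6S)-2,3-diacetoxy-1-(benzoyloxymethyl)-1,6-epoxycyclohexane-4,5-diol (CNP0171674.1)
Conditions: H2 (1 atm), Pd(OH)2/C, EtOAc, rt
Reagents that add atoms: none
Why: Palladium-catalysed hydrogenolysis of the two benzyl ethers under neutral conditions; esters and the non-benzylic oxirane are inert to it, no alkene remains, and the absence of base keeps the acetates in place.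

## Compound list

1 | D-xylose | O=C[C@H](O)[C@@H](O)[C@H](O)CO | starting material
2 | methyl α/β-D-xylofuranoside | COC1[C@H](O)[C@@H](O)[C@@H](CO)O1 | intermediate
3 | methyl 5-O-trityl-α/β-D-xylofuranoside | COC1[C@H](O)[C@@H](O)[C@@H](COC(c2ccccc2)(c2ccccc2)c2ccccc2)O1 | intermediate
4 | methyl 2,3-di-O-benzyl-5-O-trityl-α/β-D-xylofuranoside | COC1[C@H](OCc2ccccc2)[C@@H](OCc2ccccc2)[C@@H](COC(c2ccccc2)(c2ccccc2)c2ccccc2)O1 | intermediate
5 | methyl 2,3-di-O-benzyl-α/β-D-xylofuranoside | COC1[C@H](OCc2ccccc2)[C@@H](OCc2ccccc2)[C@@H](CO)O1 | intermediate
6 | methyl 2,3-di-O-benzyl-α/β-D-xylo-pentodialdo-1,4-furanoside | COC1[C@H](OCc2ccccc2)[C@@H](OCc2ccccc2)[C@@H](C=O)O1 | intermediate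
7 | naphthalen-2-ylmethanol | OCc1ccc2ccccc2c1 | starting material
8 | 2,3-dibromopropene | C=C(Br)CBr | starting material
9 | 2-bromoallyl 2-naphthylmethyl ether | C=C(Br)COCc1ccc2ccccc2c1 | intermediate
10 | [3-(naphthalen-2-ylmethoxy)prop-1-en-2-yl]lithium (not isolated) | [Li]C(=C)COCc1ccc2ccccc2c1 | intermediate
11 | [3-(naphthalen-2-ylmethoxy)prop-1-en-2-yl]magnesium bromide (not isolated) | Br[Mg]C(=C)COCc1ccc2ccccc2c1 | intermediate
12 | methyl 2,3-di-O-benzyl-6-deoxy-6-methylidene-7-O-(2-naphthylmethyl)-α/β-L-ido-heptofuranoside (5S) | COC1[C@H](OCc2ccccc2)[C@@H](OCc2ccccc2)[C@@H]([C@@H](O)C(=C)COCc2ccc3ccccc3c2)O1 | intermediate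
13 | 2,3-di-O-benzyl-6-deoxy-6-methylidene-7-O-(2-naphthylmethyl)-L-ido-heptose, lactol drawn as the furanose | OC1[C@H](OCc2ccccc2)[C@@H](OCc2ccccc2)[C@@H]([C@@H](O)C(=C)COCc2ccc3ccccc3c2)O1 | intermediate
14 | (3S,4R,5S,6S)-5,6-bis(benzyloxy)-2-[(naphthalen-2-ylmethoxy)methyl]octa-1,7-diene-3,4-diol | C=C(COCc1ccc2ccccc2c1)[C@H](O)[C@@H](O)[C@H](OCc1ccccc1)[C@@H](OCc1ccccc1)C=C | intermediate
15 | (1S,2R,3S,4S)-3,4-bis(benzyloxy)-6-[(naphthalen-2-ylmethoxy)methyl]cyclohex-5-ene-1,2-diol | O[C@H]1[C@H](OCc2ccccc2)[C@@H](OCc2ccccc2)C=C(COCc2ccc3ccccc3c2)[C@@H]1O | intermediate
16 | 4,5-di-O-benzyl-1-[(2-naphthylmethoxy)methyl]-1,6-epoxycyclohexane-2,3-diol, oxirane cis to O2 | O[C@H]1[C@H](OCc2ccccc2)[C@@H](OCc2ccccc2)[C@@H]2O[C@]2(COCc2ccc3ccccc3c2)[C@@H]1O | intermediate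
17 | 2,3-di-O-acetyl derivative of 16 | CC(=O)O[C@H]1[C@H](OCc2ccccc2)[C@@H](OCc2ccccc2)[C@@H]2O[C@]2(COCc2ccc3ccccc3c2)[C@@H]1OC(C)=O | intermediate
18 | 2,3-di-O-acetyl-4,5-di-O-benzyl-1-(hydroxymethyl)-1,6-epoxycyclohexane-2,3-diol | CC(=O)O[C@H]1[C@H](OCc2ccccc2)[C@@H](OCc2ccccc2)[C@@H]2O[C@]2(CO)[C@@H]1OC(C)=O | intermediate
19 | 2,3-di-O-acetyl-4,5-di-O-benzyl-1-(benzoyloxymethyl)-1,6-epoxycyclohexane-2,3-diol | CC(=O)O[C@H]1[C@H](OCc2ccccc2)[C@@H](OCc2ccccc2)[C@@H]2O[C@]2(COC(=O)c2ccccc2)[C@@H]1OC(C)=O | intermediate
20 | (1S,2R,3S,4R,5R,6S)-2,3-diacetoxy-1-(benzoyloxymethyl)-1,6-epoxycyclohexane-4,5-diol | CC(=O)O[C@H]1[C@H](O)[C@@H](O)[C@@H]2O[C@]2(COC(=O)c2ccccc2)[C@@H]1OC(C)=O | target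

## Step count and least certain steps

Total: 15 steps. Longest linear sequence: 14 steps from 1 (steps 1–5 and 7–15); step 6 prepares the side fragment.

Step 10 (key step). Ring closure onto the hindered 1,1-disubstituted alkene may be slow. That leaves time for intermolecular metathesis at the vinyl end and for ruthenium hydride species, formed as the catalyst decays, to migrate double bonds or isomerise the free allylic alcohol. Fallback, from 14 back to 15: silylate both hydroxyls (Et3SiOTf, 2,6-lutidine) to the bis(triethylsilyl) ether of the diene F1. Close the ring on this fully etherified diene, which also opens the way to alkylidene catalysts that do not tolerate hydroxyls, to the bis(triethylsilyl) ether of the cyclohexene F2. Remove the silyl groups (Bu4NF, AcOH) to rejoin the route at 15.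

Step 7. Incomplete chelation (an open, Felkin-type transition state) would erode the 4,5-threo selectivity, and β-elimination of the alkoxide from the alkenylmetal on warming would lower conversion. Fallback, from 6 back to 12: run the addition for conversion only, accepting 12 mixed with its C5 epimer, the D-gluco alcohol F3. Oxidise the mixture (Dess–Martin periodinane) to the single 5-ulose enone F4. Re-form the carbinol by reagent-controlled 1,2-reduction (Corey–Bakshi–Shibata: oxazaborolidine catalyst, BH3·SMe2, catalyst enantiomer chosen to deliver hydride to the face that gives the 5S alcohol), which returns 12.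

Step 11. Facial selectivity may be poor if the homoallylic O3–H on the other face competes or the pseudoequatorial O2–H steers weakly, and the acid by-product may open the new oxirane. Fallback, from 15 back to 18 in the same number of steps: acetylate first (Ac2O, pyridine, DMAP) to the cyclohexene diacetate F5. Remove the NAP group (DDQ, buffered) to the primary allylic alcohol F6. Epoxidise under reagent control by the Katsuki–Sharpless method (Ti(OiPr)4, diethyl tartrate, t-BuOOH, 4 Å sieves, CH2Cl2, −20 °C). The tartrate enantiomer is the one the facial rule assigns to the O2 face; by analogy with simple 2-substituted allylic alcohols this is expected to be the L-(+)-ester, to be confirmed on F6. This gives 18 directly.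

Step 9. The basic ylide may epimerise the α-benzyloxy aldehyde or eliminate benzyloxide from it, and the pyranose tautomer may open slowly. Fallback, from 13 back to 14: Peterson olefination. Add Me3SiCH2MgCl (excess, THF, 0 °C), a weakly basic nucleophile, to the aldehyde tautomer to give the β-hydroxysilane F7 (both epimers at the new carbinol are usable). Eliminate with KH in THF to give 14.

Step 15. Acid traces on the catalyst may open the oxirane, the hindered secondary ethers may cleave slowly, and a long reaction invites acetyl migration from O3 to O4. Fallback, from 19 directly to 20: oxidative instead of reductive debenzylation, by visible-light-promoted DDQ cleavage in wet, buffered CH2Cl2 (green light). This makes no new intermediate.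

## Further compounds

F1 | step 10 | (3S,4S,5R,6S)-5,6-bis(benzyloxy)-2-[(naphthalen-2-ylmethoxy)methyl]-3,4-bis(triethylsilyloxy)octa-1,7-diene | C=C(COCc1ccc2ccccc2c1)[C@H](O[Si](CC)(CC)CC)[C@@H](O[Si](CC)(CC)CC)[C@H](OCc1ccccc1)[C@@H](OCc1ccccc1)C=C
F2 | step 10 | 2,3-bis(triethylsilyl) ether of 15 | CC[Si](CC)(CC)O[C@H]1[C@H](OCc2ccccc2)[C@@H](OCc2ccccc2)C=C(COCc2ccc3ccccc3c2)[C@@H]1O[Si](CC)(CC)CC
F3 | step 7 | methyl 2,3-di-O-benzyl-6-deoxy-6-methylidene-7-O-(2-naphthylmethyl)-α/β-D-gluco-heptofuranoside (5R epimer of 12) | COC1[C@H](OCc2ccccc2)[C@@H](OCc2ccccc2)[C@@H]([C@H](O)C(=C)COCc2ccc3ccccc3c2)O1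
F4 | step 7 | methyl 2,3-di-O-benzyl-6-deoxy-6-methylidene-7-O-(2-naphthylmethyl)-α/β-D-xylo-heptofuranosid-5-ulose | COC1[C@H](OCc2ccccc2)[C@@H](OCc2ccccc2)[C@@H](C(=O)C(=C)COCc2ccc3ccccc3c2)O1
F5 | step 11 | 1,2-di-O-acetyl derivative of 15 (cyclohexene diacetate) | CC(=O)O[C@H]1[C@H](OCc2ccccc2)[C@@H](OCc2ccccc2)C=C(COCc2ccc3ccccc3c2)[C@@H]1OC(C)=O
F6 | step 11 | cyclohexene diacetate with free C7 hydroxyl | CC(=O)O[C@H]1[C@H](OCc2ccccc2)[C@@H](OCc2ccccc2)C=C(CO)[C@@H]1OC(C)=O
F7 | step 9 | β-hydroxysilane from addition of Me3SiCH2MgCl to 13 | C=C(COCc1ccc2ccccc2c1)[C@H](O)[C@@H](O)[C@H](OCc1ccccc1)[C@@H](OCc1ccccc1)C(O)C[Si](C)(C)C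
F0 | step 15 | none | none
A1 | alternative 1 | 4-(benzoyloxymethyl)-4-hydroxycyclohexa-2,5-dien-1-one | O=C1C=CC(O)(COC(=O)c2ccccc2)C=C1
A2 | alternative 1 | cis-fused phenylboronate of the 4,5-dihydroxycyclohex-2-enone | O=C1C[C@H]2OB(c3ccccc3)O[C@@]2(COC(=O)c3ccccc3)C=C1
A3 | alternative 2 | [(5,6-trans)-5-(tert-butyldimethylsilyloxy)-6-hydroxycyclohexa-1,3-dien-1-yl]methyl benzoate | CC(C)(C)[Si](C)(C)O[C@H]1C=CC=C(COC(=O)c2ccccc2)[C@@H]1O
A4 | alternative 2 | C1,C4-endoperoxide (2,3-dioxabicyclo[2.2.2]oct-5-ene) | CC(C)(C)[Si](C)(C)O[C@H]1[C@H]2C=C[C@@](OO2)(COC(=O)c3ccccc3)[C@@H]1O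
A5 | alternative 2 | syn 1,6:4,5-bis-oxirane from rearrangement of A4 | CC(C)(C)[Si](C)(C)O[C@H]1[C@@H]3O[C@@H]3[C@@H]2O[C@]2(COC(=O)c2ccccc2)[C@@H]1O
A6 | alternative 3 | protected myo-inosose (O2, O3 PMB; O4 benzyl; O5, O6 acetonide; C1 ketone) | COc1ccc(CO[C@H]2[C@H](OCc3ccccc3)[C@H]3OC(C)(C)O[C@H]3C(=O)[C@@H]2OCc2ccc(OC)cc2)cc1
A7 | alternative 3 | spiro-oxirane of the 1-C-methylene inositol | COc1ccc(CO[C@H]2[C@H](OCc3ccccc3)[C@H]3OC(C)(C)O[C@H]3[C@@]3(CO3)[C@@H]2OCc2ccc(OC)cc2)cc1
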